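**Plan**

- Target: 17-(3,5-dihydroxyphenyl)heptadecan-2-one, no stereocentre. The arene is numbered C1 (chain), C3 and C5 (oxygens).
- Enabling feature: the 1-alkyl-3,5-dioxygenated benzene ring with hydrogen at C2, C4 and C6. C6, C1, C2 and the oxygen-bearing C3 are the four ring carbons of a 3-alkylcyclobutenone; C4 and C5 are the two carbons of ethoxyacetylene.
- Retrosynthesis: cut the O–ethyl bond at C5, then the CH3–C(=O) bond of the chain (Weinreb amide, back to an ester). Next cut arene bonds C3–C4 and C5–C6 (with C2–C3 opened and re-closed) to give the cyclobutenone and ethoxyacetylene. Then take the cyclobutenone back to a terminal alkyne and dichloroketene, and the alkyne back to acetylide and 16-bromohexadecanoic acid.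
- Forward: the chain is joined first (acetylide alkylation), the four-membered ring is built on the alkyne, the benzene ring (the only ring of the target) arises in step 5, and the methyl ketone and the free resorcinol are released last.
- Stereochemistry: none to set. The only control needed is the regiochemistry of the ketene/ynol ether [2+2] event, which follows from the polarity of the two partners.

Key step: step 5

Remark: the chain terminus is carried through the ring-forming steps as an ethyl ester and becomes the methyl ketone only after the arene exists, because a ketone or its dioxolane would meet ZnCl2 and an acyl chloride in the dichloroketene step. Compounds 1, 2, 5 and 9 (9 as a solution in hexanes) are assumed to be purchased.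

**Route**

Step 1
Reactants: 1 16-bromohexadecanoic acid; 2 lithium acetylide–ethylenediamine complex (LiC≡CH·H2NCH2CH2NH2)
Product: 3 octadec-17-ynoic acid
Conditions: 2 (3.5 equiv), DMSO, 15 °C → rt; then aq. HCl
Reagents that add atoms: lithium acetylide–ethylenediamine complex (compound 2), [Li+].[C-]#C.NCCN
Why: SN2 alkylation of an acetylide by a primary bromide: the first equivalent of 2 turns the acid into an inert lithium carboxylate and the next displaces bromide in dipolar aprotic DMSO, the established way from ω-bromo acids to ω-alkynoic acids.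

Step 2
Reactants: 3 octadec-17-ynoic acid
Product: 4 ethyl octadec-17-ynoate
Conditions: EtOH, cat. H2SO4, reflux
Reagents that add atoms: ethanol, CCO
Why: Fischer esterification in excess ethanol masks the acid against the ketene of step 3, and the ethyl ester is chosen so that the ethanol solvent of step 4 cannot scramble it; the terminal alkyne is inert.

Step 3
Reactants: 4 ethyl octadec-17-ynoate; 5 trichloroacetyl chloride
Product: 7 ethyl 16-(4,4-dichloro-3-oxocyclobut-1-en-1-yl)hexadecanoate, via dichloroketene 6 (not isolated)
Conditions: Zn–Cu couple, 5 (slow addition), Et2O/DME, rt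
Reagents that add atoms: trichloroacetyl chloride (compound 5), ClC(=O)C(Cl)(Cl)Cl
Why: Dichloroketene 6, generated by zinc dechlorination of 5, undergoes thermal [2+2] cycloaddition with the terminal alkyne, its carbonyl carbon bonding to the terminal CH so that the chain sits at C3 of the cyclobutenone, while DME ties up the ZnCl2 formed and the ester stays untouched.

Step 4
Reactants: 7 ethyl 16-(4,4-dichloro-3-oxocyclobut-1-en-1-yl)hexadecanoate
Product: 8 ethyl 16-(3-oxocyclobut-1-en-1-yl)hexadecanoate
Conditions: Zn dust, AcOH, TMEDA, EtOH, 0 °C → rt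
Reagents that add atoms: none
Why: Zinc reduction of the two α-chloro ketone C–Cl bonds through zinc enolates that are protonated by acetic acid, in the TMEDA-buffered medium that is standard for converting 4,4-dichlorocyclobutenones into 3-alkylcyclobutenones without opening the strained ring.

Step 5
Reactants: 8 ethyl 16-(3-oxocyclobut-1-en-1-yl)hexadecanoate; 9 ethoxyacetylene
Product: 14 ethyl 16-(3-ethoxy-5-hydroxyphenyl)hexadecanoate, via vinylketene 10 (not isolated), via 4-vinylcyclobutenone 11 (not isolated), via dienylketene 12 (not isolated), via cyclohexa-2,4-dienone 13 (not isolated)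
Conditions: 9 (3 equiv), PhMe, 80 → 110 °C, sealed tube
Reagents that add atoms: ethoxyacetylene (compound 9), CCOC#C
Why: Thermal 4π electrocyclic opening of 8 breaks its C1–C4 bond and gives vinylketene 10, whose ketene C=C undergoes [2+2] cycloaddition with 9, the nucleophilic unsubstituted alkyne carbon attacking the ketene carbonyl carbon, to give 4-vinylcyclobutenone 11 (new arene bonds C3–C4 and C5–C6). A second, reversible 4π opening gives dienylketene 12, whose (18E) isomer closes by thermal disrotatory 6π electrocyclisation, forming the six-membered carbocycle through the bond between the ketene carbon and the methylidene carbon (arene C2–C3), and tautomerisation of dienone 13 to the phenol makes the sequence irreversible. The closest known reaction type is the Danheiser benzannulation of cyclobutenones with heterosubstituted alkynes. No stereocentre remains, since the single sp3 centre of 11 is racemic and is erased on ring opening. The selectivity needed is regiochemical and is secured by the polarisation of the ynol ether, which places the ethoxy-bearing carbon on the former C2 of 8 and therefore meta to both the new hydroxyl and the chain; the excess of 9 keeps 10 from being lost to dimerisation or to the phenol already formed, and the ester is a spectator to all four pericyclic events.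

Step 6
Reactants: 14 ethyl 16-(3-ethoxy-5-hydroxyphenyl)hexadecanoate
Product: 15 16-(3-ethoxy-5-hydroxyphenyl)-N-methoxy-N-methylhexadecanamide
Conditions: MeNHOMe·HCl (2 equiv), iPrMgCl (5 equiv), THF, −20 → 0 °C; aq. NH4Cl
Reagents that add atoms: N,O-dimethylhydroxylamine hydrochloride, CNOC.Cl
Why: Weinreb amide formation from an ester with the magnesium amide ClMgN(OMe)Me made in the flask from the hydroxylamine salt and iPrMgCl; the phenol is merely deprotonated (one extra equivalent of base is allowed for it) and the aryl ethyl ether is inert.

Step 7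
Reactants: 15 16-(3-ethoxy-5-hydroxyphenyl)-N-methoxy-N-methylhexadecanamide
Product: 16 17-(3-ethoxy-5-hydroxyphenyl)heptadecan-2-one
Conditions: MeMgBr (4 equiv), THF, 0 °C; aq. NH4Cl
Reagents that add atoms: methylmagnesium bromide (MeMgBr), C[Mg]Br
Why: Weinreb ketone synthesis: MeMgBr adds once to give a magnesium-chelated tetrahedral adduct that survives until the aqueous quench, so no tertiary alcohol forms, and the first equivalent is spent on the phenol, whose phenoxide is a spectator.

Step 8
Reactants: 16 17-(3-ethoxy-5-hydroxyphenyl)heptadecan-2-one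
Product: 17 17-(3,5-dihydroxyphenyl)heptadecan-2-one (hansfordiol B)
Conditions: BBr3 (4 equiv), CH2Cl2, −78 → 0 °C; then H2O
Reagents that add atoms: none
Why: Lewis-acid dealkylation of an aryl alkyl ether: BBr3 coordinates the ether oxygen, bromide removes the ethyl group by SN2, and hydrolysis of the aryl borates frees both phenols, while the ketone is only reversibly complexed at low temperature.

**Compound list**

1 | 16-bromohexadecanoic acid | OC(=O)CCCCCCCCCCCCCCCBr | starting material
2 | lithium acetylide–ethylenediamine complex, LiC≡CH·H2NCH2CH2NH2 | [Li+].[C-]#C.NCCN | starting material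
3 | octadec-17-ynoic acid | OC(=O)CCCCCCCCCCCCCCCC#C | intermediate
4 | ethyl octadec-17-ynoate | CCOC(=O)CCCCCCCCCCCCCCCC#C | intermediate
5 | trichloroacetyl chloride | ClC(=O)C(Cl)(Cl)Cl | starting material
6 | dichloroketene (not isolated) | ClC(Cl)=C=O | intermediate
7 | ethyl 16-(4,4-dichloro-3-oxocyclobut-1-en-1-yl)hexadecanoate | CCOC(=O)CCCCCCCCCCCCCCCC1=CC(=O)C1(Cl)Cl | intermediate
8 | ethyl 16-(3-oxocyclobut-1-en-1-yl)hexadecanoate | CCOC(=O)CCCCCCCCCCCCCCCC1=CC(=O)C1 | intermediate
9 | ethoxyacetylene | CCOC#C | starting material
10 | ethyl 17-methylidene-19-oxononadec-18-enoate (vinylketene, not isolated) | CCOC(=O)CCCCCCCCCCCCCCCC(=C)C=C=O | intermediate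
11 | ethyl 17-(2-ethoxy-4-oxocyclobut-2-en-1-yl)octadec-17-enoate (4-vinylcyclobutenone, racemic, not isolated) | CCOC(=O)CCCCCCCCCCCCCCCC(=C)C1C(OCC)=CC1=O | intermediate
12 | ethyl (18E)-19-ethoxy-17-methylidene-21-oxohenicosa-18,20-dienoate (dienylketene, not isolated) | CCOC(=O)CCCCCCCCCCCCCCCC(=C)/C=C(OCC)\C=C=O | intermediate
13 | ethyl 16-(3-ethoxy-5-oxocyclohexa-1,3-dien-1-yl)hexadecanoate (cyclohexa-2,4-dienone, not isolated) | CCOC(=O)CCCCCCCCCCCCCCCC1=CC(OCC)=CC(=O)C1 | intermediate
14 | ethyl 16-(3-ethoxy-5-hydroxyphenyl)hexadecanoate | CCOC(=O)CCCCCCCCCCCCCCCc1cc(O)cc(OCC)c1 | intermediate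
15 | 16-(3-ethoxy-5-hydroxyphenyl)-N-methoxy-N-methylhexadecanamide | CON(C)C(=O)CCCCCCCCCCCCCCCc1cc(O)cc(OCC)c1 | intermediate
16 | 17-(3-ethoxy-5-hydroxyphenyl)heptadecan-2-one | CC(=O)CCCCCCCCCCCCCCCc1cc(O)cc(OCC)c1 | intermediate
17 | 17-(3,5-dihydroxyphenyl)heptadecan-2-one (hansfordiol B) | CC(=O)CCCCCCCCCCCCCCCc1cc(O)cc(O)c1 | target

**Summary**

Total step count: 8. Longest linear sequence: 8 steps (1 → 17).

Steps most likely to fail:

Step 3. The unactivated alkyne may add dichloroketene too slowly, so that the ketene is lost to oligomerisation, and the strained chlorinated enone may degrade under the Lewis-acidic zinc salts. The fallback sets out from 4 and uses a keteniminium [2+2] cycloaddition instead of a ketene. N,N-Dimethylacetamide, Tf2O and 2,4,6-collidine in 1,2-dichloroethane should generate N,N-dimethylketeniminium trifluoromethanesulfonate F1. At reflux this should add to the alkyne of 4 with the same regiochemistry to give ethyl 16-[3-(dimethyliminio)cyclobut-1-en-1-yl]hexadecanoate trifluoromethanesulfonate F2. Hydrolysis with aq. NaHCO3 should give the chlorine-free cyclobutenone directly, so the fallback bypasses steps 3 and 4 and comes back to the route at 8.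

Step 5. Ethoxyacetylene may be lost through volatility, thermal fragmentation or polymerisation before the vinylketene is intercepted, leaving the vinylketene to dimerise or to acylate the phenol already formed. The fallback sets out from 8 and 9 and replaces the volatile alkyne by its C-silylated, distillable derivative.
- Lithiation of 9 (n-BuLi, THF, −78 °C) and quenching with Me3SiCl should give (ethoxyethynyl)trimethylsilane F3.
- Heating F3 with 8 in toluene should run the same cascade, the silyl-bearing carbon bonding to the ketene carbonyl carbon. The intermediates are ethyl 17-[2-ethoxy-4-oxo-3-(trimethylsilyl)cyclobut-2-en-1-yl]octadec-17-enoate F4, ethyl (18E)-19-ethoxy-17-methylidene-21-oxo-20-(trimethylsilyl)henicosa-18,20-dienoate F5 and ethyl 16-[3-ethoxy-5-oxo-4-(trimethylsilyl)cyclohexa-1,3-dien-1-yl]hexadecanoate F6.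
- The cascade should end at ethyl 16-[3-ethoxy-5-hydroxy-4-(trimethylsilyl)phenyl]hexadecanoate F7.
- Protodesilylation of this doubly oxygen-activated arylsilane (CF3CO2H, CH2Cl2, rt) returns the route to 14.

Step 8. Under BBr3 and the HBr it releases, the enolisable methyl ketone may condense with the electron-rich resorcinol ring or with itself, and cleavage of the ethyl ether may stall. The fallback sets out from 14 and moves the ether cleavage to the ester stage, where no ketone is present.
- BBr3 in CH2Cl2 (−78 → 0 °C, ethanol quench to restore any cleaved ester) should give ethyl 16-(3,5-dihydroxyphenyl)hexadecanoate F8.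
- MeNHOMe·HCl and iPrMgCl, with two further equivalents of base for the phenols, should give 16-(3,5-dihydroxyphenyl)-N-methoxy-N-methylhexadecanamide F9.
- MeMgBr in THF should then give the target, so the fallback comes back to the route at 17.

**Further compounds**

F1 | step 3 | N,N-dimethylketeniminium trifluoromethanesulfonate | C=C=[N+](C)C.[O-]S(=O)(=O)C(F)(F)F
F2 | step 3 | ethyl 16-[3-(dimethyliminio)cyclobut-1-en-1-yl]hexadecanoate trifluoromethanesulfonate | CCOC(=O)CCCCCCCCCCCCCCCC1=CC(=[N+](C)C)C1.[O-]S(=O)(=O)C(F)(F)F
F3 | step 5 | (ethoxyethynyl)trimethylsilane | CCOC#C[Si](C)(C)C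
F4 | step 5 | ethyl 17-[2-ethoxy-4-oxo-3-(trimethylsilyl)cyclobut-2-en-1-yl]octadec-17-enoate | CCOC(=O)CCCCCCCCCCCCCCCC(=C)C1C(OCC)=C([Si](C)(C)C)C1=O
F5 | step 5 | ethyl (18E)-19-ethoxy-17-methylidene-21-oxo-20-(trimethylsilyl)henicosa-18,20-dienoate | CCOC(=O)CCCCCCCCCCCCCCCC(=C)/C=C(OCC)\C([Si](C)(C)C)=C=O
F6 | step 5 | ethyl 16-[3-ethoxy-5-oxo-4-(trimethylsilyl)cyclohexa-1,3-dien-1-yl]hexadecanoate | CCOC(=O)CCCCCCCCCCCCCCCC1=CC(OCC)=C([Si](C)(C)C)C(=O)C1
F7 | step 5 | ethyl 16-[3-ethoxy-5-hydroxy-4-(trimethylsilyl)phenyl]hexadecanoate | CCOC(=O)CCCCCCCCCCCCCCCc1cc(O)c([Si](C)(C)C)c(OCC)c1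
F8 | step 8 | ethyl 16-(3,5-dihydroxyphenyl)hexadecanoate | CCOC(=O)CCCCCCCCCCCCCCCc1cc(O)cc(O)c1
F9 | step 8 | 16-(3,5-dihydroxyphenyl)-N-methoxy-N-methylhexadecanamide | CON(C)C(=O)CCCCCCCCCCCCCCCc1cc(O)cc(O)c1
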